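The readings are calculated on assumed constants, noise included.

A small charge of free catalyst, 0.76 mM, has to turn substrate into intermediate and then, with partner, intermediate into product, and you may feed one reagent slowly.

| setting | Sunday's | Thursday's | Tuesday's | violet | teal | grey |
|---|---|---|---|---|---|---|
| substrate | 0.40 M | 0.40 M | 0.40 M | 0.40 M | 0.40 M (fed, over 2.0 h) | 0.40 M |
| partner | 0.48 M | 0.24 M | 0.36 M | 0.480 M (fed, over 2.0 h) | 0.480 M | 0.480 M |
| free catalyst | 0.76 mM | 0.76 mM | 0.76 mM | 0.76 mM | 0.76 mM | 0.76 mM |
| remark | run made earlier | run made earlier | run made earlier | all else is in the flask from the start; the feed brings no volume worth counting | all else is in the flask from the start; the feed brings no volume worth counting | everything together at the start |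
| time |  |  |  | 5.0 h | 5.0 h | 5.0 h |

| run | time / h | product / % | substrate / % |
|---|---|---|---|
| Sunday's | 0.667 | 2.4 | 34.5 |
| Sunday's | 1.33 | 8.7 | 12.2 |
| Sunday's | 2.00 | 9.8 | 3.3 |
| Sunday's | 2.50 | 10.6 | 2.9 |
| Sunday's | 3.00 | 8.5 | 1.6 |
| Thursday's | 0.333 | 0.4 | 58.0 |
| Thursday's | 0.667 | 2.0 | 34.8 |
| Thursday's | 1.00 | 0 | 19.3 |
| Thursday's | 2.00 | 3.4 | 3.7 |
| Thursday's | 4.00 | 6.0 | 2.6 |
| Tuesday's | 0.833 | 2.4 | 27.0 |
| Tuesday's | 1.50 | 6.2 | 8.9 |
| Tuesday's | 2.50 | 6.6 | 3.5 |
| Tuesday's | 3.00 | 10.6 | 0.8 |
| Tuesday's | 4.00 | 9.1 | 0.2 |

(readings scatter by 1 percentage point)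

1. the flask that comes out highest in amount of product, in percent of the substrate charged, or "all alike" when all lie within 1.5 percentage points (violet / teal / grey / all alike)
2. product at the end, in percent of the substrate charged, violet
3. product at the end, in percent of the substrate charged, teal
4. product at the end, in percent of the substrate charged, grey

- the numbers in the tables scatter with a standard deviation of 1 percentage point
- steps that have been proposed: substrate + free catalyst -> free catalyst + intermediate; partner + free catalyst + intermediate -> free catalyst + product; partner + free catalyst -> spent catalyst; partner -> decomposed reagent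

Follow Sunday's run, which has grey's charges. In the first instants substrate falls pseudo-first-order, at 1.60 h⁻¹ by Sunday's first reading and 1.58 h⁻¹ by Thursday's, with half the partner, so the partner level does not show in this step.

By 2.00 h, Sunday's substrate reads 3.3% and its product 9.8%, which leaves 86.9% as intermediate.

Yet product then stays near 9.63%, which points to the partner going, by the proposed step to decomposed reagent. My own reckoning takes that 2.00 h as two lifetimes of partner:

partner rate = 1.00 h⁻¹

overlap = substrate rate / (substrate rate + partner rate) = 61.5%

This overlap share is the part of the partner's work that falls after substrate has become intermediate. Sunday's level then implies a ceiling, the product at full overlap. Averaging the same sum over parcels fed steadily for 2.0 h gives each flask its share: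

ceiling = 9.63% / 61.5% = 15.7%

violet: 88.4% of the ceiling = 13.9%

teal: 26.6% of the ceiling = 4.16%

The forecast names violet, with 15.3% for violet, 4.6% for teal and 10.8% for grey, on the ground that “feeding spares partner”. Its figures stand above mine, in the same order.

The flasks put violet highest: violet 14.8%, teal 5.99%, grey 11.6%.

    substrate + free catalyst → free catalyst + intermediate (k = 35.6 M⁻¹ min⁻¹)
    partner + free catalyst + intermediate → free catalyst + product (k = 7.47 M⁻² min⁻¹)
    partner + free catalyst → spent catalyst (k = 4.74 × 10⁻⁴ M⁻¹ min⁻¹)
    partner → decomposed reagent (k = 0.0126 min⁻¹)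

At 2.50 h, violet still holds 30.6% of its partner, more than the 11.9% in grey. The constants give a substrate rate of 1.62 h⁻¹ and a partner rate of 0.756 h⁻¹, so the overlap share for grey becomes 68.2%. Grey's 11.6% over that gives a ceiling of 16.9%, and teal's share by the same sum, 35.2%, makes 5.95% of that, against the 5.99% teal reached. The same ceiling with violet's share, 90.6%, scaled to 0.29 M of partner, gives 9.27%; the neighbour flask, violet's recipe with that charge, ends at 9.25%.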